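## Retrosynthetic overview

1. The cyclohexene is formed last by an exo-selective enzymatic [4+2] between dienophile **18** (2,2',4,4'-tetrahydroxychalcone) and the (2S)-flavanone dehydroprenyl diene **12**; this sets C3″, C4″ and C5″ (all-trans).
2. Diene **12** comes from Suzuki coupling of a silyl-protected (2S)-5'-bromoflavanone with an (E)-dienyl boronate, then buffered desilylation.
3. The bromoflavanone comes from Rh-catalysed asymmetric 1,4-addition of an arylboronic acid to 7-O-MOM-chromone; this sets flavanone C2, the first stereocentre.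
4. Chalcone **18** comes from a Claisen–Schmidt condensation of MOM-protected resacetophenone and 2,4-dihydroxybenzaldehyde.
5. Ring order: the chromanone ring is bought preformed (7-hydroxychromone) and its stereocentre is created in step 4; the cyclohexene ring is made in step 14.

Assumptions (one line each):
- The exo-selective Morus alba Diels–Alderase (MaDA-3 type) is available by heterologous expression and is used as a catalyst; my recollection is that MaDA-3 is the exo-selective member of this family, which should be confirmed.
- The (S)-ligand in step 4 is chosen by analogy with (S)-BINAP giving (S)-3-arylcyclohexanones; confirm the sense by chiral HPLC/CD and use the ent-ligand if it is reversed.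
- Numbered compounds are those whose skeleton is carried to the target; protecting-group and boron reagents are given by name and SMILES in each step.

## Route

**Step 1**
Reactants: **1** 4,6-dibromobenzene-1,3-diol (4,6-dibromoresorcinol)
Product: **2** 1,5-dibromo-2,4-bis(methoxymethoxy)benzene
Conditions: MOMCl (2.5 equiv), i-Pr2NEt, CH2Cl2, 0 °C → rt
Reagents that add atoms: chloromethyl methyl ether, COCCl
Why: Simple O-alkylation (acetal protection) of both phenols gives a base-stable, lithiation-compatible diether.

**Step 2**
Reactants: **2**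
Product: **3** [5-bromo-2,4-bis(methoxymethoxy)phenyl]boronic acid
Conditions: n-BuLi (1.05 equiv), THF, −78 °C; B(Oi-Pr)3, −78 °C → rt; sat. aq NH4Cl
Reagents that add atoms: triisopropyl borate, CC(C)OB(OC(C)C)OC(C)C; water, O
Why: Mono Br/Li exchange (the OMOM-chelated aryllithium resists a second exchange, and the remaining Br is meta so no aryne can form) followed by borate trapping and mild hydrolysis gives the boronic acid with MOM groups intact.

**Step 3**
Reactants: **4** 7-hydroxy-4H-chromen-4-one
Product: **5** 7-(methoxymethoxy)-4H-chromen-4-one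
Conditions: MOMCl, i-Pr2NEt, CH2Cl2, 0 °C → rt
Reagents that add atoms: chloromethyl methyl ether, COCCl
Why: O-alkylation of the acidic 7-OH masks the phenol so it cannot quench the aryl-rhodium species in the next step.

**Step 4**
Reactants: **5** and **3** (2.5 equiv)
Product: **6** (2S)-2-[5-bromo-2,4-bis(methoxymethoxy)phenyl]-7-(methoxymethoxy)chroman-4-one
Conditions: [RhCl(C2H4)2]2 (2.5 mol %), (S)-MeO-F12-BIPHEP (5.5 mol %), aq KOH (20 mol %), toluene/H2O 10:1, 35 °C
Reagents that add atoms: none
Why: Hayashi–Miyaura Rh(I)-catalysed asymmetric 1,4-addition of the aryl-rhodium to the chromone sets C2 as S under ligand control, and the aryl bromide and MOM ethers are inert to Rh(I).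

**Step 5**
Reactants: **6**
Product: **7** (2S)-2-(5-bromo-2,4-dihydroxyphenyl)-7-hydroxychroman-4-one
Conditions: HCl (ca. 2 M, from AcCl/MeOH), MeOH/THF, 0 °C → rt; check ee by chiral HPLC
Reagents that add atoms: none
Why: Acid-catalysed acetal cleavage removes all three MOM groups at room temperature, where C2–O ring-opening of the flavanone should be slow (ee checked), and it is done before the acid-labile diene exists.

**Step 6**
Reactants: **7**
Product: **8** (2S)-2-[5-bromo-2,4-bis(tert-butyldimethylsilyloxy)phenyl]-7-(tert-butyldimethylsilyloxy)chroman-4-one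
Conditions: TBSCl (4 equiv), imidazole (6 equiv), DMF, 0 °C → rt
Reagents that add atoms: tert-butyldimethylsilyl chloride, CC(C)(C)[Si](C)(C)Cl
Why: Silylation under weakly basic conditions swaps in protecting groups that can later be removed with buffered fluoride, without acid or strong base.

**Step 7**
Reactants: **9** 2-methylbut-1-en-3-yne
Product: **10** (E)-4,4,5,5-tetramethyl-2-(3-methylbuta-1,3-dien-1-yl)-1,3,2-dioxaborolane
Conditions: HBpin (1.05 equiv), Cp2Zr(H)Cl (5 mol %), Et3N (10 mol %), neat, sealed tube, 60 °C
Reagents that add atoms: pinacolborane, [H]B1OC(C)(C)C(C)(C)O1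
Why: Zirconium-catalysed syn-hydroboration of the terminal alkyne (faster than the 1,1-disubstituted alkene) gives the (E)-dienyl boronate only.

**Step 8**
Reactants: **8** and **10** (1.5 equiv)
Product: **11** (2S)-2-{2,4-bis(tert-butyldimethylsilyloxy)-5-[(1E)-3-methylbuta-1,3-dien-1-yl]phenyl}-7-(tert-butyldimethylsilyloxy)chroman-4-one
Conditions: SPhos Pd G3 (3 mol %), K3PO4 (2 equiv), degassed THF/H2O 10:1, 40 °C, 3 h
Reagents that add atoms: none
Why: Suzuki–Miyaura coupling with retention of alkene geometry installs the (E)-diene; a highly active catalyst allows mild base and low temperature so C2 is not epimerised by E1cB ring-opening.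

**Step 9**
Reactants: **11**
Product: **12** (2S)-2-{2,4-dihydroxy-5-[(1E)-3-methylbuta-1,3-dien-1-yl]phenyl}-7-hydroxychroman-4-one
Conditions: TBAF/AcOH (1:1, 3.5 equiv), THF, 0 °C, 30 min; pH 7 buffer work-up; use at once
Reagents that add atoms: none
Why: Buffered fluoride desilylation is near neutral, so the acid-sensitive o-hydroxyaryl diene (which would cyclise to a dimethylchromene) and the base-sensitive flavanone centre both survive.

**Step 10**
Reactants: **13** 1-(2,4-dihydroxyphenyl)ethanone
Product: **14** 1-[2-hydroxy-4-(methoxymethoxy)phenyl]ethanone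
Conditions: MOMCl (1.1 equiv), K2CO3, acetone, 0 °C → rt
Reagents that add atoms: chloromethyl methyl ether, COCCl
Why: Selective O-alkylation of the 4-OH occurs because the 2-OH is hydrogen-bonded to the ketone and much less nucleophilic.

**Step 11**
Reactants: **15** 2,4-dihydroxybenzaldehyde
Product: **16** 2,4-bis(methoxymethoxy)benzaldehyde
Conditions: NaH (2.4 equiv), MOMCl (2.4 equiv), DMF, 0 °C → rt
Reagents that add atoms: chloromethyl methyl ether, COCCl
Why: Full deprotonation forces alkylation of the chelated 2-OH as well, giving a base-stable aldehyde for the aldol step.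

**Step 12**
Reactants: **14** and **16**
Product: **17** (E)-3-[2,4-bis(methoxymethoxy)phenyl]-1-[2-hydroxy-4-(methoxymethoxy)phenyl]prop-2-en-1-one
Conditions: KOH (50 % aq), EtOH, rt, 24 h; then dilute AcOH to pH 6
Reagents that add atoms: none
Why: Claisen–Schmidt aldol condensation with E1cB dehydration gives the thermodynamically favoured (E)-enone, and MOM ethers are stable to hydroxide.

**Step 13**
Reactants: **17**
Product: **18** (E)-1,3-bis(2,4-dihydroxyphenyl)prop-2-en-1-one (2,2',4,4'-tetrahydroxychalcone)
Conditions: 3 M HCl, MeOH, 50 °C, 30–45 min (monitor; stop before flavanone/flavylium formation)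
Reagents that add atoms: none
Why: Brief acid-catalysed acetal cleavage frees the four phenols, with the chelated 2'-hydroxychalcone kept intact by the short reaction time.

**Step 14**
Reactants: **12** (1 equiv) and **18** (1.2 equiv)
Product: **19** guangsangon N
Conditions: exo-selective FAD-dependent intermolecular Diels–Alderase (Morus alba MaDA-3 type), Tris-HCl 50 mM pH 7.5, 10 % DMSO, 37 °C, dark, 12–24 h; EtOAc extraction, RP-HPLC
Reagents that add atoms: none
Why: The Diels–Alderase holds the (E)-chalcone and the (E)-diene in an exo transition state for a concerted [4+2], so the 4″,5″-trans relationship follows from the chalcone geometry, the 3″,4″-trans relationship from the exo mode, and the absolute configuration (3″R,4″R,5″S) from the enzyme pocket, while the remote C2 (S) is untouched at near-neutral pH.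

## Compound list

1 | 4,6-dibromobenzene-1,3-diol | Oc1cc(O)c(Br)cc1Br | starting material
2 | 1,5-dibromo-2,4-bis(methoxymethoxy)benzene | COCOc1cc(OCOC)c(Br)cc1Br | intermediate
3 | [5-bromo-2,4-bis(methoxymethoxy)phenyl]boronic acid | COCOc1cc(OCOC)c(B(O)O)cc1Br | intermediate
4 | 7-hydroxy-4H-chromen-4-one | O=c1ccoc2cc(O)ccc12 | starting material
5 | 7-(methoxymethoxy)-4H-chromen-4-one | COCOc1ccc2c(c1)occc2=O | intermediate
6 | (2S)-2-[5-bromo-2,4-bis(methoxymethoxy)phenyl]-7-(methoxymethoxy)chroman-4-one | COCOc1cc(OCOC)c(Br)cc1[C@@H]1CC(=O)c2ccc(OCOC)cc2O1 | intermediate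
7 | (2S)-2-(5-bromo-2,4-dihydroxyphenyl)-7-hydroxychroman-4-one | Oc1cc(O)c(Br)cc1[C@@H]1CC(=O)c2ccc(O)cc2O1 | intermediate
8 | (2S)-2-[5-bromo-2,4-bis(TBS-oxy)phenyl]-7-(TBS-oxy)chroman-4-one | CC(C)(C)[Si](C)(C)Oc1cc(O[Si](C)(C)C(C)(C)C)c(Br)cc1[C@@H]1CC(=O)c2ccc(O[Si](C)(C)C(C)(C)C)cc2O1 | intermediate
9 | 2-methylbut-1-en-3-yne | C=C(C)C#C | starting material
10 | (E)-4,4,5,5-tetramethyl-2-(3-methylbuta-1,3-dien-1-yl)-1,3,2-dioxaborolane | CC(=C)/C=C/B1OC(C)(C)C(C)(C)O1 | intermediate
11 | (2S)-2-{2,4-bis(TBS-oxy)-5-[(1E)-3-methylbuta-1,3-dien-1-yl]phenyl}-7-(TBS-oxy)chroman-4-one | CC(=C)/C=C/c1cc([C@@H]2CC(=O)c3ccc(O[Si](C)(C)C(C)(C)C)cc3O2)c(O[Si](C)(C)C(C)(C)C)cc1O[Si](C)(C)C(C)(C)C | intermediate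
12 | (2S)-2-{2,4-dihydroxy-5-[(1E)-3-methylbuta-1,3-dien-1-yl]phenyl}-7-hydroxychroman-4-one | CC(=C)/C=C/c1cc([C@@H]2CC(=O)c3ccc(O)cc3O2)c(O)cc1O | intermediate
13 | 1-(2,4-dihydroxyphenyl)ethanone | CC(=O)c1ccc(O)cc1O | starting material
14 | 1-[2-hydroxy-4-(methoxymethoxy)phenyl]ethanone | CC(=O)c1ccc(OCOC)cc1O | intermediate
15 | 2,4-dihydroxybenzaldehyde | O=Cc1ccc(O)cc1O | starting material
16 | 2,4-bis(methoxymethoxy)benzaldehyde | O=Cc1ccc(OCOC)cc1OCOC | intermediate
17 | (E)-3-[2,4-bis(methoxymethoxy)phenyl]-1-[2-hydroxy-4-(methoxymethoxy)phenyl]prop-2-en-1-one | COCOc1ccc(C(=O)/C=C/c2ccc(OCOC)cc2OCOC)c(O)c1 | intermediate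
18 | (E)-1,3-bis(2,4-dihydroxyphenyl)prop-2-en-1-one | O=C(/C=C/c1ccc(O)cc1O)c1ccc(O)cc1O | intermediate
19 | guangsangon N: (2S)-flavanone; all-trans 1″-methylcyclohex-1″-ene with C3″ (R, flavanone aryl), C4″ (R, 2,4-dihydroxybenzoyl), C5″ (S, 2,4-dihydroxyphenyl) | CC1=C[C@@H](c2cc([C@@H]3CC(=O)c4ccc(O)cc4O3)c(O)cc2O)[C@H](C(=O)c2ccc(O)cc2O)[C@@H](c2ccc(O)cc2O)C1 | target

## Summary

Total steps: 14.
Longest linear sequence: 8 steps (1 → 2 → 4 → 5 → 6 → 8 → 9 → 14).

Three steps most likely to fail, each with one fallback:

1. **Step 14 (enzymatic exo [4+2]).** The flavanone-bearing diene may be a poor substrate, exo selectivity may erode, or C2 may partly epimerise in buffer (a 2R diastereomer would be removed by HPLC). Fallback: a non-enzymatic cycloaddition of the peracetylated diene with the chalcone carrying only a free 2'-OH, promoted by a chiral VANOL/BINOL–borate Lewis acid; the exo adduct is separated and the acetates are removed with neutral NH4OAc in aqueous MeOH.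

2. **Step 4 (Rh 1,4-addition).** The ortho-alkoxy, electron-rich boronic acid may protodeboronate or transmetallate slowly, giving low conversion or ee. Fallback: build the racemic flavanone by Claisen–Schmidt condensation of **14** with 5-bromo-2,4-bis(methoxymethoxy)benzaldehyde and NaOAc-mediated oxa-Michael closure, then obtain the 2S ketone by catalytic kinetic resolution with Ru–TsDPEN asymmetric transfer hydrogenation (the 2R enantiomer is reduced to the flavanol and separated).

3. **Steps 8–9 (Suzuki then desilylation).** Aqueous base may cause partial desilylation and C2 epimerisation, or the free diene may cyclise on isolation. Fallback: protect **7** as the triacetate and install the diene by base-free Stille coupling with (E)-tributyl(3-methylbuta-1,3-dienyl)stannane, then cleave the acetates with neutral NH4OAc in aqueous MeOH (or a lipase) immediately before the enzymatic step.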